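**Plan**

- Each quinone ring is numbered C1(=O), C2(OH), C3(tether), C4(=O), C5(OMe), C6(Me). The retrosynthesis first removes the C2–O bond (via the C2/C3 epoxide) and the C4 oxygen, leading back to a tethered bis(3-methoxy-2-methylphenol).
- In each arene the bonds C1–C6, C4–C5 and C1–C2 are then cut. C1–C4 with the tether come from a 3-alkylcyclobutenone, and C5/C6 with OMe and Me come from 1-methoxypropyne.
- Enabling feature: the contiguous triad C1(O)–C6(CH3)–C5(OCH3), with the tether on C3 across the ring from C6 and no carbon substituent on C2 or C4, is the pattern a cyclobutenone/ynol ether benzannulation delivers. Both rings are identical and sit at the ends of an inert (CH2)14 chain, so one operation can build both.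
- Forward: double acetylide alkylation gives the C18 diyne, dichloroketene cycloaddition and dechlorination give both four-membered rings, and one benzannulation forms both six-membered rings. The oxidation level is then raised (quinone, epoxide, hydroxyquinone).
- Stereochemistry: the target has none. The epoxide stereocentres of the penultimate compound are transient and are erased in the last step.

Key step: step 5

Remark: the target carries no stereocentre or defined double-bond geometry; 1,14-dibromotetradecane is taken to be a catalogue compound; every tethered intermediate reacts at both ends, so steps 1, 2 and 5 each consume two molecules of the partner per molecule of substrate.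

**Route**

Step 1
Reactants: 1 1,14-dibromotetradecane; 2 lithium acetylide ethylenediamine complex
Product: 3 octadeca-1,17-diyne
Conditions: 2 (3 equiv), DMSO/THF, 0 to 20 °C
Reagents that add atoms: none
Why: Twofold SN2 alkylation of the acetylide at the two primary bromides (two molecules of 2 per molecule of 1) in a dipolar aprotic medium is the standard way to terminal alkynes, and the low temperature should keep base-induced alkyne migration negligible.

Step 2
Reactants: 3 octadeca-1,17-diyne; 4 trichloroacetyl chloride
Product: 6 3,3'-(tetradecane-1,14-diyl)bis(4,4-dichlorocyclobut-2-en-1-one), via dichloroketene 5 (not isolated)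
Conditions: 4 (5 equiv), zinc–copper couple Zn(Cu), Et2O/DME, 20–35 °C
Reagents that add atoms: none
Why: Each alkyne terminus takes up one molecule of dichloroketene, so two molecules of 4 are consumed per molecule of 3 and the remaining excess covers ketene oligomerisation; the ketene, released by zinc dehalogenation of the acid chloride, adds in a regioselective ketene–alkyne [2+2] cycloaddition (carbonyl carbon to the terminal CH), the established entry to 3-alkyl-4,4-dichlorocyclobutenones, and any allylic chloride-shift isomer converges on the same product in step 3.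

Step 3
Reactants: 6 3,3'-(tetradecane-1,14-diyl)bis(4,4-dichlorocyclobut-2-en-1-one)
Product: 7 3,3'-(tetradecane-1,14-diyl)bis(cyclobut-2-en-1-one)
Conditions: Zn dust, AcOH, TMEDA, EtOH, 0 to 20 °C
Reagents that add atoms: none
Why: Reductive dehalogenation of the α-chloro ketone positions by zinc in amine-buffered acetic acid should strip all four chlorines without reducing or isomerising the strained enone, as is routine for 3-alkylcyclobutenones.

Step 4
Reactants: 8 2-chloro-1,1-dimethoxyethane
Product: 10 1-methoxyprop-1-yne, via sodium methoxyacetylide 9 (not isolated)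
Conditions: NaNH2 (3.1 equiv), liquid NH3, −35 °C; then MeI, −35 °C; cold aqueous work-up (pentane), careful distillation
Reagents that add atoms: iodomethane, CI
Why: Three equivalents of amide should effect the double elimination (loss of methanol and of HCl) and leave the alkynyl ether as its sodium salt, which is C-methylated by iodomethane in liquid ammonia, the classical ynol ether synthesis from chloroacetaldehyde acetals.

Step 5
Reactants: 7 3,3'-(tetradecane-1,14-diyl)bis(cyclobut-2-en-1-one); 10 1-methoxyprop-1-yne
Product: 15 5,5'-(tetradecane-1,14-diyl)bis(3-methoxy-2-methylphenol), via bis-vinylketene 11 (not isolated), via bis(4-alkenylcyclobutenone) 12 (not isolated), via bis-dienylketene 13 (not isolated), via bis-cyclohexadienone 14 (not isolated)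
Conditions: 10 (4 equiv), toluene (ca. 0.1 M), sealed tube, 80 °C then 110 °C; then KOH, MeOH, 20 °C; acidify
Reagents that add atoms: none
Why: Heating opens each cyclobutenone by 4π electrocyclic ring opening to a vinylketene (11), which adds one molecule of the electron-rich ynol ether in a [2+2] cycloaddition to a 4-alkenylcyclobutenone (12); a second 4π opening gives the dienylketene with the ketenyl and vinyl groups cis (13), which cyclises to the cyclohexa-2,4-dienone (14) and tautomerises to the phenol, so that two molecules of 10 are incorporated per molecule of 7. The closest known reaction type is the Danheiser benzannulation of 3-alkylcyclobutenones with 1-alkoxyalkynes, run here at both termini of one saturated tether. Each six-membered ring closes by a thermal disrotatory 6π electrocyclisation that joins the former ketene carbonyl carbon to the former cyclobutenone CH2 (C1–C2), after the [2+2] step has made C1–C6 and C4–C5. No stereocentre has to be controlled, because the single sp3 ring carbon of each half of 12 ends up aromatic. The step needs regiocontrol in the ketene–alkyne cycloaddition: the oxygen lone pair polarises the ynol ether so that its CH3-bearing carbon attacks the ketene C=O carbon and its OCH3-bearing carbon joins the ketene α-carbon, which puts CH3 next to the phenolic carbon, OCH3 one position further and the tether opposite CH3. It also needs the ketene to be captured by alkyne and not by product phenol, which the excess ynol ether, the moderate dilution and the closing KOH/MeOH treatment (cleaving any aryl ester) should ensure.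

Step 6
Reactants: 15 5,5'-(tetradecane-1,14-diyl)bis(3-methoxy-2-methylphenol)
Product: 16 5,5'-(tetradecane-1,14-diyl)bis(3-methoxy-2-methylcyclohexa-2,5-diene-1,4-dione)
Conditions: (KSO3)2NO (5 equiv), aq. KH2PO4, methyltrioctylammonium chloride (cat.), CH2Cl2/H2O, 20 °C
Reagents that add atoms: potassium nitrosodisulfonate (Fremy's salt), [K+].[K+].[O]N(S(=O)(=O)[O-])S(=O)(=O)[O-]
Why: In the Teuber oxidation two equivalents of the nitroxyl radical per phenol deliver oxygen to the unsubstituted position para to OH (C4) and should give the para-quinone, with phase transfer bringing the lipophilic bis-phenol into contact with the salt.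

Step 7
Reactants: 16 5,5'-(tetradecane-1,14-diyl)bis(3-methoxy-2-methylcyclohexa-2,5-diene-1,4-dione)
Product: 17 1,1'-(tetradecane-1,14-diyl)bis(3-methoxy-4-methyl-7-oxabicyclo[4.1.0]hept-3-ene-2,5-dione), as a mixture of diastereomers
Conditions: 30% H2O2, Na2CO3, THF/EtOH/H2O, 0 °C
Reagents that add atoms: hydrogen peroxide, OO
Why: In this Weitz–Scheffer epoxidation hydroperoxide should add at C2, the only unsubstituted ring carbon and β to the more electrophilic C4 carbonyl (the C1 carbonyl is damped as part of the vinylogous ester MeO–C5=C6–C1=O), and the enolate then closes the oxirane across C2–C3; each oxirane is cis-fused by ring constraint, and its configuration relative to the remote ring is immaterial because all four stereocentres disappear in step 8.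

Step 8
Reactants: 17 1,1'-(tetradecane-1,14-diyl)bis(3-methoxy-4-methyl-7-oxabicyclo[4.1.0]hept-3-ene-2,5-dione)
Product: 18 3,3'-(tetradecane-1,14-diyl)bis(2-hydroxy-5-methoxy-6-methylcyclohexa-2,5-diene-1,4-dione) (target)
Conditions: conc. H2SO4 (substrate added as a concentrated CH2Cl2 solution), 0 to 20 °C; then ice/H2O
Reagents that add atoms: none
Why: Acid-promoted isomerisation of an α,β-epoxy diketone: loss of the epoxide hydrogen at C2 with opening of the C3–O bond leaves the oxygen on C2 and restores the quinone as its 2-hydroxy form, the classical conversion of quinone epoxides bearing one ring hydrogen into hydroxyquinones, and only this regiochemistry is possible because C3 is quaternary.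

**Compound list**

1 | 1,14-dibromotetradecane | BrCCCCCCCCCCCCCCBr | starting material
2 | lithium acetylide ethylenediamine complex | [Li]C#C.NCCN | starting material
3 | octadeca-1,17-diyne | C#CCCCCCCCCCCCCCCC#C | intermediate
4 | trichloroacetyl chloride | O=C(Cl)C(Cl)(Cl)Cl | starting material
5 | dichloroketene | O=C=C(Cl)Cl | intermediate (not isolated)
6 | 3,3'-(tetradecane-1,14-diyl)bis(4,4-dichlorocyclobut-2-en-1-one) | O=C1C=C(CCCCCCCCCCCCCCC2=CC(=O)C2(Cl)Cl)C1(Cl)Cl | intermediate
7 | 3,3'-(tetradecane-1,14-diyl)bis(cyclobut-2-en-1-one) | O=C1C=C(CCCCCCCCCCCCCCC2=CC(=O)C2)C1 | intermediate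
8 | 2-chloro-1,1-dimethoxyethane | COC(CCl)OC | starting material
9 | sodium methoxyacetylide | [Na+].[C-]#COC | intermediate (not isolated)
10 | 1-methoxyprop-1-yne | COC#CC | intermediate
11 | 3,18-dimethylideneicosa-1,19-diene-1,20-dione (bis-vinylketene; both ends drawn at the same stage, the two ends react independently) | O=C=CC(=C)CCCCCCCCCCCCCCC(=C)C=C=O | intermediate (not isolated)
12 | 4,4'-(octadeca-1,17-diene-2,17-diyl)bis(3-methoxy-2-methylcyclobut-2-en-1-one) (bis(4-alkenylcyclobutenone); ring sp3 centres unassigned and transient) | COC1=C(C)C(=O)C1C(=C)CCCCCCCCCCCCCCC(=C)C1C(=O)C(C)=C1OC | intermediate (not isolated)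
13 | 3,22-dimethoxy-2,23-dimethyl-5,20-dimethylidenetetracosa-1,3,21,23-tetraene-1,24-dione (bis-dienylketene; ketenyl and vinyl cis on each central double bond) | O=C=C(C)/C(OC)=C\C(=C)CCCCCCCCCCCCCCC(=C)/C=C(OC)\C(C)=C=O | intermediate (not isolated)
14 | 5,5'-(tetradecane-1,14-diyl)bis(3-methoxy-2-methylcyclohexa-2,4-dien-1-one) (bis-cyclohexadienone) | COC1=C(C)C(=O)CC(CCCCCCCCCCCCCCC2=CC(OC)=C(C)C(=O)C2)=C1 | intermediate (not isolated)
15 | 5,5'-(tetradecane-1,14-diyl)bis(3-methoxy-2-methylphenol) | COc1cc(CCCCCCCCCCCCCCc2cc(O)c(C)c(OC)c2)cc(O)c1C | intermediate
16 | 5,5'-(tetradecane-1,14-diyl)bis(3-methoxy-2-methylcyclohexa-2,5-diene-1,4-dione) | COC1=C(C)C(=O)C=C(CCCCCCCCCCCCCCC2=CC(=O)C(C)=C(OC)C2=O)C1=O | intermediate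
17 | 1,1'-(tetradecane-1,14-diyl)bis(3-methoxy-4-methyl-7-oxabicyclo[4.1.0]hept-3-ene-2,5-dione) (each oxirane cis-fused, racemic; diastereomer mixture across the two rings) | COC1=C(C)C(=O)C2OC2(CCCCCCCCCCCCCCC23OC2C(=O)C(C)=C(OC)C3=O)C1=O | intermediate
18 | 3,3'-(tetradecane-1,14-diyl)bis(2-hydroxy-5-methoxy-6-methylcyclohexa-2,5-diene-1,4-dione) | COC1=C(C)C(=O)C(O)=C(CCCCCCCCCCCCCCC2=C(O)C(=O)C(C)=C(OC)C2=O)C1=O | target

**Step count**

Total steps: 8. Longest linear sequence: 7 (steps 1, 2, 3, 5, 6, 7, 8); step 4 is a one-step branch that joins at step 5.

**Steps most likely to fail**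

Step 5. Because the substrate is bifunctional, a ketene end of one molecule may acylate an already formed phenol end of another and lead to oligomeric esters. The volatile ynol ether may also be lost from the hot mixture, or one end may stall at the alkenylcyclobutenone stage. The fallback replaces the cycloaddition by a cross-coupling and uses known chemistry. It sets out from 1, which with Mg in THF should give tetradecane-1,14-diylbis(magnesium bromide) F1. Kumada–Corriu coupling of F1 with two equivalents of purchased 5-bromo-1,3-dimethoxy-2-methylbenzene (COc1cc(Br)cc(OC)c1C) under PdCl2(dppf) catalysis should give 1,14-bis(3,5-dimethoxy-4-methylphenyl)tetradecane F2. NaSEt in DMF at about 140 °C should then cleave one of the two equivalent methyl ethers in each ring, the phenoxide formed protecting the second, and the sequence comes back to the route at 15.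

Step 8. Concentrated acid may cleave the vinylogous methyl ester or char the material, and poor solubility of the lipophilic bis-epoxide may leave the opening incomplete. The fallback sets out from 16 and replaces steps 7 and 8. Thiele–Winter acetoxylation (Ac2O, cat. HClO4, 20 °C) adds acetate at C2, the only free ring position, and should give 3,3'-(tetradecane-1,14-diyl)bis(5-methoxy-6-methylbenzene-1,2,4-triyl) hexaacetate F3. Methanolysis with HCl/MeOH under N2 should release 3,3'-(tetradecane-1,14-diyl)bis(5-methoxy-6-methylbenzene-1,2,4-triol) F4, and FeCl3 in aqueous MeOH should oxidise F4 to the hydroxyquinone, coming back to the route at 18.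

Step 2. The cycloaddition may stop after one alkyne, and dichloroketene polymerisation and chloride migration may erode throughput at both ends, which also burdens the zinc reduction of step 3. The fallback sets out from 3 and replaces steps 2 and 3. N,N-Dimethylacetamide, Tf2O and 2,4,6-collidine in ClCH2CH2Cl at reflux should generate N,N-dimethylketeniminium trifluoromethanesulfonate F5. Its [2+2] cycloaddition to both terminal alkynes, with the same regiochemistry as a ketene, should give 3,3'-(tetradecane-1,14-diyl)bis(N,N-dimethylcyclobut-2-en-1-iminium) bis(trifluoromethanesulfonate) F6. Aqueous NaHCO3 hydrolysis of the iminium groups should then deliver the bis-cyclobutenone without chlorinated intermediates, coming back to the route at 7.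

**Further compounds**

F1 | step 5 | tetradecane-1,14-diylbis(magnesium bromide) | Br[Mg]CCCCCCCCCCCCCC[Mg]Br
F2 | step 5 | 1,14-bis(3,5-dimethoxy-4-methylphenyl)tetradecane | COc1cc(CCCCCCCCCCCCCCc2cc(OC)c(C)c(OC)c2)cc(OC)c1C
F3 | step 8 | 3,3'-(tetradecane-1,14-diyl)bis(5-methoxy-6-methylbenzene-1,2,4-triyl) hexaacetate | COc1c(C)c(OC(C)=O)c(OC(C)=O)c(CCCCCCCCCCCCCCc2c(OC(C)=O)c(OC(C)=O)c(C)c(OC)c2OC(C)=O)c1OC(C)=O
F4 | step 8 | 3,3'-(tetradecane-1,14-diyl)bis(5-methoxy-6-methylbenzene-1,2,4-triol) | COc1c(C)c(O)c(O)c(CCCCCCCCCCCCCCc2c(O)c(O)c(C)c(OC)c2O)c1O
F5 | step 2 | N,N-dimethylketeniminium trifluoromethanesulfonate | C=C=[N+](C)C.[O-]S(=O)(=O)C(F)(F)F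
F6 | step 2 | 3,3'-(tetradecane-1,14-diyl)bis(N,N-dimethylcyclobut-2-en-1-iminium) bis(trifluoromethanesulfonate) | C[N+](C)=C1C=C(CCCCCCCCCCCCCCC2=CC(=[N+](C)C)C2)C1.[O-]S(=O)(=O)C(F)(F)F.[O-]S(=O)(=O)C(F)(F)F
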